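The C3/C5 syn-diacetate of the target is pseudo-meso: the C2–C6 segment is mirror-symmetric, and only the guaiacyl ring on C1 and the syringyl ring on C7 break the symmetry. C2–C6 are therefore taken from a meso cis-cyclopentene-1,3-diol locked as a bridged di-tert-butylsilylene, whose alkene carbons become C2 and C6. A chiral ruthenium carbene opens this cyclopentene ring with O-benzyl-4-vinylguaiacol in one operation. It forges C1=C2 and C6=C7 and differentiates the two ends, so C3 and C5 become defined in the absolute sense while the dioxasilinane ring keeps them syn. Hydroboration/Suzuki coupling then attaches the syringyl ring to C7.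

Key step: step 4

Remark: the sense of induction of the chiral carbene on this new bicycle cannot be predicted with certainty; the route assumes that one of its two antipodes gives (4S,6R)-8, to be confirmed at diol 12 before material is carried on. Heptane numbering of the target is used throughout (C1 bears the guaiacyl ring, C7 the syringyl ring).

Step 1
Reactants: 1 cis-cyclopent-4-ene-1,3-diol (meso); 2 di-tert-butylsilyl bis(trifluoromethanesulfonate)
Product: 3 meso-(1R,5S)-3,3-di-tert-butyl-2,4-dioxa-3-silabicyclo[3.2.1]oct-6-ene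
Conditions: 2 (slow addition), 2,6-lutidine, CH2Cl2 (high dilution), 0 °C to rt
Reagents that add atoms: none
Why: Silylene formation from a 1,3-diol and a silyl bis-triflate should close the second Si–O bond intramolecularly, because the cis oxygens of the cyclopentene envelope sit at about the O···O distance of a dioxasilinane; no stereocenter changes and the product stays meso.

Step 2
Reactants: 4 2-methoxy-4-vinylphenol
Product: 5 1-(benzyloxy)-2-methoxy-4-vinylbenzene
Conditions: BnBr, K2CO3, DMF, rt (trace BHT)
Reagents that add atoms: benzyl bromide, BrCc1ccccc1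
Why: Williamson ether synthesis on the phenoxide, run at room temperature with a radical inhibitor so that the styrene should not polymerise.

Step 3
Reactants: 6 4-bromo-2,6-dimethoxyphenol
Product: 7 2-(benzyloxy)-5-bromo-1,3-dimethoxybenzene
Conditions: BnBr, K2CO3, DMF, 60 °C
Reagents that add atoms: benzyl bromide, BrCc1ccccc1
Why: Williamson ether synthesis, in which the flanked 2,6-dimethoxyphenoxide should still alkylate cleanly with the unhindered benzyl bromide on gentle warming.

Step 4
Reactants: 3 meso-(1R,5S)-3,3-di-tert-butyl-2,4-dioxa-3-silabicyclo[3.2.1]oct-6-ene; 5 1-(benzyloxy)-2-methoxy-4-vinylbenzene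
Product: 8 (4S,6R)-4-[(E)-2-(4-benzyloxy-3-methoxyphenyl)ethenyl]-2,2-di-tert-butyl-6-ethenyl-1,3,2-dioxasilinane (4,6-cis)
Conditions: chiral Ru(II) 2-isopropoxybenzylidene with a bidentate N-mesityl NHC–binaphthyl-2-olate ligand (5 mol %, the antipode that gives (4S,6R)-8), 5 (3 equiv), THF, 22 °C
Reagents that add atoms: none
Why: Proposed new method: the chiral Ru benzylidene generated from 5 adds [2+2] to the strained alkene of 3 on its exo face (anti to the O–Si–O bridge, where the tert-butyl groups do not interfere), cycloreversion of the ruthenacyclobutane opens the carbocycle with ArCH= on one former alkene carbon and Ru= on the other, and this alkylidene takes the CH2 group of a second molecule of 5 to release the vinyl terminus and return the benzylidene, so that 5 delivers C1 with its aryl ring as well as C7 and no coproduct is formed. The closest known reaction type is the catalytic enantioselective ring-opening/cross-metathesis of meso norbornenes, 8-oxabicyclo[3.2.1]octenes and cyclobutenes with styrenes; opening of the carbocycle of a 2,4-dioxa-3-silabicyclo[3.2.1]octene has not been shown. No ring is closed: the cyclopentene is opened and the 1,3,2-dioxasilinane is carried through unchanged. C3 and C5 keep the cis relationship built into the meso bicycle, and their absolute configuration follows from the catalyst, which decides which of the two enantiotopic alkene carbons is bonded to the benzylidene carbon. The step needs this group selectivity, ring opening in preference to oligomerisation and no further metathesis of the product; strain release from the bridged envelope, the excess of 5 that keeps the benzylidene as the chain carrier, and the hindered α-silyloxy product alkenes secure the last two. The E/Z ratio at C1=C2 is of no consequence, since this bond is saturated in step 6.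

Step 5
Reactants: 8 (4S,6R)-4-[(E)-2-(4-benzyloxy-3-methoxyphenyl)ethenyl]-2,2-di-tert-butyl-6-ethenyl-1,3,2-dioxasilinane; 7 2-(benzyloxy)-5-bromo-1,3-dimethoxybenzene
Product: 10 (4S,6S)-4-[(E)-2-(4-benzyloxy-3-methoxyphenyl)ethenyl]-6-[2-(4-benzyloxy-3,5-dimethoxyphenyl)ethyl]-2,2-di-tert-butyl-1,3,2-dioxasilinane, via B-alkyl-9-BBN borane 9 (not isolated)
Conditions: 9-BBN, THF, 0 °C to rt; then 7, Pd(OAc)2 (5 mol %), SPhos (10 mol %), K3PO4·H2O, THF, 60 °C
Reagents that add atoms: 9-borabicyclo[3.3.1]nonane (9-BBN-H), B1C2CCCC1CCC2 (its boron and ring stay in intermediate 9 only; product 10 keeps one hydrogen from it)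
Why: Anti-Markovnikov hydroboration with 9-BBN should select the monosubstituted vinyl group over the 1,2-disubstituted styrenyl alkene, and the primary alkyl group is then transferred to the aryl bromide in a B-alkyl Suzuki–Miyaura coupling that leaves C3 and C5 untouched (the descriptor at C5 changes only because the CIP priorities change).

Step 6
Reactants: 10 (4S,6S)-4-[(E)-2-(4-benzyloxy-3-methoxyphenyl)ethenyl]-6-[2-(4-benzyloxy-3,5-dimethoxyphenyl)ethyl]-2,2-di-tert-butyl-1,3,2-dioxasilinane
Product: 11 (4R,6S)-4-[2-(4-benzyloxy-3-methoxyphenyl)ethyl]-6-[2-(4-benzyloxy-3,5-dimethoxyphenyl)ethyl]-2,2-di-tert-butyl-1,3,2-dioxasilinane (4,6-cis)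
Conditions: TsNHNH2 (excess, in portions), NaOAc, DME/H2O, 85 °C
Reagents that add atoms: none
Why: Diimide reduction transfers H2 to the C1=C2 bond in a concerted syn fashion and should touch neither the benzyl ethers nor the allylic C–O bond, so no stereocenter is formed or lost.

Step 7
Reactants: 11 (4R,6S)-4-[2-(4-benzyloxy-3-methoxyphenyl)ethyl]-6-[2-(4-benzyloxy-3,5-dimethoxyphenyl)ethyl]-2,2-di-tert-butyl-1,3,2-dioxasilinane
Product: 12 (3R,5S)-1-(4-benzyloxy-3-methoxyphenyl)-7-(4-benzyloxy-3,5-dimethoxyphenyl)heptane-3,5-diol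
Conditions: HF·pyridine, pyridine, THF, 0 °C to rt
Reagents that add atoms: none
Why: Fluoride-driven cleavage of the silylene (strong Si–F bonds) under buffered conditions should free the syn-diol with benzyl and methyl ethers inert and both carbinol configurations retained.

Step 8
Reactants: 12 (3R,5S)-1-(4-benzyloxy-3-methoxyphenyl)-7-(4-benzyloxy-3,5-dimethoxyphenyl)heptane-3,5-diol
Product: 13 (3R,5S)-1-(4-benzyloxy-3-methoxyphenyl)-7-(4-benzyloxy-3,5-dimethoxyphenyl)heptane-3,5-diyl diacetate
Conditions: Ac2O, pyridine, DMAP (cat.), CH2Cl2, rt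
Reagents that add atoms: acetic anhydride, CC(=O)OC(C)=O
Why: DMAP-catalysed acylation should esterify both secondary alcohols with retention while the two phenols remain masked as benzyl ethers.

Step 9
Reactants: 13 (3R,5S)-1-(4-benzyloxy-3-methoxyphenyl)-7-(4-benzyloxy-3,5-dimethoxyphenyl)heptane-3,5-diyl diacetate
Product: 14 (3R,5S)-1-(4-hydroxy-3-methoxyphenyl)-7-(4-hydroxy-3,5-dimethoxyphenyl)heptane-3,5-diyl diacetate (CNP0327377.1)
Conditions: H2 (1 atm), 10% Pd/C, EtOAc, rt
Reagents that add atoms: none
Why: Catalytic hydrogenolysis should cleave the two aryl benzyl ethers under neutral conditions, and the acetates are safe because, after step 6, they are neither allylic nor benzylic.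

Compound list
1 | cis-cyclopent-4-ene-1,3-diol, meso (1R,3S) | O[C@H]1C[C@@H](O)C=C1 | starting material
2 | di-tert-butylsilyl bis(trifluoromethanesulfonate) | CC(C)(C)[Si](OS(=O)(=O)C(F)(F)F)(OS(=O)(=O)C(F)(F)F)C(C)(C)C | starting material
3 | meso-(1R,5S)-3,3-di-tert-butyl-2,4-dioxa-3-silabicyclo[3.2.1]oct-6-ene | O1[C@H]2C[C@@H](O[Si]1(C(C)(C)C)C(C)(C)C)C=C2 | intermediate
4 | 2-methoxy-4-vinylphenol | COc1cc(C=C)ccc1O | starting material
5 | 1-(benzyloxy)-2-methoxy-4-vinylbenzene | COc1cc(C=C)ccc1OCc1ccccc1 | intermediate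
6 | 4-bromo-2,6-dimethoxyphenol | COc1cc(Br)cc(OC)c1O | starting material
7 | 2-(benzyloxy)-5-bromo-1,3-dimethoxybenzene | COc1cc(Br)cc(OC)c1OCc1ccccc1 | intermediate
8 | (4S,6R)-4-[(E)-2-(4-benzyloxy-3-methoxyphenyl)ethenyl]-2,2-di-tert-butyl-6-ethenyl-1,3,2-dioxasilinane | COc1cc(/C=C/[C@@H]2C[C@H](C=C)O[Si](C(C)(C)C)(C(C)(C)C)O2)ccc1OCc1ccccc1 | intermediate
9 | (4S,6S)-4-[(E)-2-(4-benzyloxy-3-methoxyphenyl)ethenyl]-6-[2-(9-borabicyclo[3.3.1]nonan-9-yl)ethyl]-2,2-di-tert-butyl-1,3,2-dioxasilinane | COc1cc(/C=C/[C@@H]2C[C@H](CCB3C4CCCC3CCC4)O[Si](C(C)(C)C)(C(C)(C)C)O2)ccc1OCc1ccccc1 | intermediate (not isolated)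
10 | (4S,6S)-4-[(E)-2-(4-benzyloxy-3-methoxyphenyl)ethenyl]-6-[2-(4-benzyloxy-3,5-dimethoxyphenyl)ethyl]-2,2-di-tert-butyl-1,3,2-dioxasilinane | COc1cc(/C=C/[C@@H]2C[C@H](CCc3cc(OC)c(OCc4ccccc4)c(OC)c3)O[Si](C(C)(C)C)(C(C)(C)C)O2)ccc1OCc1ccccc1 | intermediate
11 | (4R,6S)-4-[2-(4-benzyloxy-3-methoxyphenyl)ethyl]-6-[2-(4-benzyloxy-3,5-dimethoxyphenyl)ethyl]-2,2-di-tert-butyl-1,3,2-dioxasilinane | COc1cc(CC[C@@H]2C[C@H](CCc3cc(OC)c(OCc4ccccc4)c(OC)c3)O[Si](C(C)(C)C)(C(C)(C)C)O2)ccc1OCc1ccccc1 | intermediate
12 | (3R,5S)-1-(4-benzyloxy-3-methoxyphenyl)-7-(4-benzyloxy-3,5-dimethoxyphenyl)heptane-3,5-diol | COc1cc(CC[C@@H](O)C[C@H](CCc2cc(OC)c(OCc3ccccc3)c(OC)c2)O)ccc1OCc1ccccc1 | intermediate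
13 | (3R,5S)-1-(4-benzyloxy-3-methoxyphenyl)-7-(4-benzyloxy-3,5-dimethoxyphenyl)heptane-3,5-diyl diacetate | COc1cc(CC[C@@H](OC(C)=O)C[C@H](CCc2cc(OC)c(OCc3ccccc3)c(OC)c2)OC(C)=O)ccc1OCc1ccccc1 | intermediate
14 | (3R,5S)-1-(4-hydroxy-3-methoxyphenyl)-7-(4-hydroxy-3,5-dimethoxyphenyl)heptane-3,5-diyl diacetate | COc1cc(CC[C@H](C[C@H](CCc2cc(OC)c(O)c(OC)c2)OC(C)=O)OC(C)=O)ccc1O | target

Total step count: 9. Longest linear sequence: 7 steps (steps 1, 4, 5, 6, 7, 8, 9, from diol 1).

Steps most likely to fail

Step 4. Enantiotopic-group discrimination may be poor on this untested bicycle, the bridged cyclopentene may open too slowly, or the opened alkylidene may oligomerise instead of being capped by the styrene. The fallback builds the pseudo-meso diol on an acyclic route of known reactions; it sets out from 7 and from commercial zingerone, 4-(4-hydroxy-3-methoxyphenyl)butan-2-one, and comes back at 12. Heck reaction of 7 with allyl alcohol under phase-transfer conditions (Pd(OAc)2, Bu4NCl, NaHCO3, DMF, 80 °C) should give 3-(4-benzyloxy-3,5-dimethoxyphenyl)propanal F1. Benzylation of zingerone (BnBr, K2CO3, DMF) should give 4-(4-benzyloxy-3-methoxyphenyl)butan-2-one F2. The boron enolate of F2, formed on the methyl side with the appropriate antipode of diisopinocampheylboron chloride and Et3N, is added to F1 in a reagent-controlled boron aldol reaction, which should give (5S)-1-(4-benzyloxy-3-methoxyphenyl)-7-(4-benzyloxy-3,5-dimethoxyphenyl)-5-hydroxyheptan-3-one F3. Its enantiomeric purity would be raised by crystallisation or chiral chromatography if required. Narasaka–Prasad reduction (Et2BOMe, NaBH4, THF/MeOH, −78 °C) then sets C3 syn to C5 through the boron chelate and should deliver 12, from which steps 8 and 9 follow.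

Step 5. Hydroboration may be incomplete or may touch the styrenyl alkene, and oxidative addition to the electron-rich aryl bromide may be slow enough for protodeboronation or β-hydride elimination of the alkylborane to take over. The fallback sets out from 8 and 7 and comes back at 11. Mizoroki–Heck arylation of the terminal vinyl group of 8 with 7 (Pd2(dba)3, P(t-Bu)3, Cy2NMe, dioxane, 80 °C) should give (4S,6R)-4-[(E)-2-(4-benzyloxy-3-methoxyphenyl)ethenyl]-6-[(E)-2-(4-benzyloxy-3,5-dimethoxyphenyl)ethenyl]-2,2-di-tert-butyl-1,3,2-dioxasilinane F4. Both styrenyl double bonds are then saturated with diimide under the conditions of step 6 (larger excess of hydrazide) to give 11.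

Step 1. Intermolecular silylation may outrun closure of the strained bridge, giving oligomeric silyl ethers instead of the bicycle. The fallback separates the two Si–O bond formations; it sets out from 1 and comes back at 3. Monosilylation of 1 with di-tert-butylchlorosilane (imidazole, DMF, 0 °C) should give cis-4-[(di-tert-butylsilyl)oxy]cyclopent-2-en-1-ol F5 (racemic, which is immaterial because closure restores the mirror plane). A separate base-catalysed intramolecular dehydrogenative Si–O coupling (cat. KOt-Bu, THF, dilute, rt to 50 °C) then closes the bridge with loss of hydrogen to give 3.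

Further compounds
F1 | step 4 | 3-(4-benzyloxy-3,5-dimethoxyphenyl)propanal | COc1cc(CCC=O)cc(OC)c1OCc1ccccc1
F2 | step 4 | 4-(4-benzyloxy-3-methoxyphenyl)butan-2-one | COc1cc(CCC(C)=O)ccc1OCc1ccccc1
F3 | step 4 | (5S)-1-(4-benzyloxy-3-methoxyphenyl)-7-(4-benzyloxy-3,5-dimethoxyphenyl)-5-hydroxyheptan-3-one | COc1cc(CCC(=O)C[C@H](CCc2cc(OC)c(OCc3ccccc3)c(OC)c2)O)ccc1OCc1ccccc1
F4 | step 5 | (4S,6R)-4-[(E)-2-(4-benzyloxy-3-methoxyphenyl)ethenyl]-6-[(E)-2-(4-benzyloxy-3,5-dimethoxyphenyl)ethenyl]-2,2-di-tert-butyl-1,3,2-dioxasilinane | COc1cc(/C=C/[C@@H]2C[C@H](/C=C/c3cc(OC)c(OCc4ccccc4)c(OC)c3)O[Si](C(C)(C)C)(C(C)(C)C)O2)ccc1OCc1ccccc1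
F5 | step 1 | cis-4-[(di-tert-butylsilyl)oxy]cyclopent-2-en-1-ol (racemic) | O[C@H]1C[C@@H](O[SiH](C(C)(C)C)C(C)(C)C)C=C1
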